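**Plan**
1. Ring labels: A = 4-hydroxyphenyl, B = central trisubstituted benzene, C = 1,4-phenylene, D = salicylic acid ring. The first cut is the CH2–CH2 bond of the C/D bridge (toluate anion plus aldehyde), with the acid masked as the lactone C–O bond of a 3-aryl-3,4-dihydroisocoumarin. The second cut takes ring B apart at C1–C6 and C4–C5.
2. Enabling feature: ring B carries OMe at C1, the CH2CH2 bridge to ring A at C3 and the ring C aryloxy oxygen at C5, all mutually meta, with H at C2, C4 and C6. A 3-alkylcyclobutenone (C1–C4) and an oxygen-substituted terminal alkyne (C5, C6) give exactly this pattern, so the diaryl ether oxygen can arrive on the alkyne.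
3. Forward: rings A, C and D are bought as arenes. The cyclobutenone is grown on the ring A arm (propargylation, dichloroketene [2+2], dechlorination). The ynol ether is made on the ring C phenol (trichloroethylene, then n-BuLi). Ring B is the only ring built and arises when the two are heated together.
4. Then follow O-methylation at C1, release of the ring C aldehyde and attachment of ring D. A single hydrogenolysis removes both benzyl groups and opens the lactone to the acid.
5. Stereochemistry: the target is achiral. The one transient centre (C3 of the lactone) is formed racemic and is erased in the last step.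

Key step: step 8

Remark: ring B is numbered C1 (OMe), C3 (bridge to ring A), C5 (aryloxy). Lactone positions follow isochroman-1-one numbering.

**Step 1**
Reactants: 1 4-benzyloxybenzyl chloride; 2 1-(trimethylsilyl)propyne
Product: 4 [4-(4-benzyloxyphenyl)but-1-yn-1-yl]trimethylsilane, via 3-lithio-1-(trimethylsilyl)propyne 3 (not isolated)
Conditions: 2, n-BuLi, THF, −78 °C; then 1, −78 °C to rt
Reagents that add atoms: none
Why: Propargylic lithiation of a silyl-capped propyne followed by SN2 alkylation with a reactive benzylic chloride is a standard three-carbon homologation, and the silyl group blocks the alkyne terminus and disfavours allene formation.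

**Step 2**
Reactants: 4 [4-(4-benzyloxyphenyl)but-1-yn-1-yl]trimethylsilane
Product: 5 1-benzyloxy-4-(but-3-yn-1-yl)benzene
Conditions: K2CO3, MeOH–THF, rt
Reagents that add atoms: none
Why: Base-promoted methanolysis of the alkynyl C–Si bond (protodesilylation) is mild enough to leave the benzyl ether untouched.

**Step 3**
Reactants: 5 1-benzyloxy-4-(but-3-yn-1-yl)benzene; 6 trichloroacetyl chloride
Product: 8 3-[2-(4-benzyloxyphenyl)ethyl]-4,4-dichlorocyclobut-2-en-1-one, via dichloroketene 7 (not isolated)
Conditions: Zn–Cu couple, Et2O–DME, slow addition of 6, rt to 35 °C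
Reagents that add atoms: none
Why: Dichloroketene from zinc dechlorination of 6 undergoes the well-known regioselective [2+2] cycloaddition with terminal alkynes, its carbonyl carbon bonding to the unsubstituted alkyne carbon, while DME binds ZnCl2 and protects the benzyl ether.

**Step 4**
Reactants: 8 3-[2-(4-benzyloxyphenyl)ethyl]-4,4-dichlorocyclobut-2-en-1-one
Product: 9 3-[2-(4-benzyloxyphenyl)ethyl]cyclobut-2-en-1-one
Conditions: Zn dust, AcOH, TMEDA, EtOH, 0 °C to rt
Reagents that add atoms: none
Why: Zinc reduction in amine-buffered acetic acid is the standard reductive dechlorination of 4,4-dichlorocyclobutenones to 3-alkylcyclobutenones and spares the enone C=C and the benzyl ether.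

**Step 5**
Reactants: 10 4-hydroxybenzyl alcohol
Product: 11 4-[(tert-butyldimethylsilyloxy)methyl]phenol
Conditions: TBSCl (1.05 equiv), imidazole, DMF, 0 °C
Reagents that add atoms: tert-butyldimethylsilyl chloride, CC(C)(C)[Si](C)(C)Cl
Why: With one equivalent of silyl chloride the primary benzylic alcohol is silylated in preference to the phenol, a routine selective protection of this diol.

**Step 6**
Reactants: 11 4-[(tert-butyldimethylsilyloxy)methyl]phenol; 12 trichloroethylene
Product: 14 tert-butyl({4-[(E)-1,2-dichlorovinyloxy]phenyl}methoxy)dimethylsilane, via dichloroacetylene 13 (not isolated)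
Conditions: K2CO3, DMF, 70 °C
Reagents that add atoms: none
Why: Base converts trichloroethylene into dichloroacetylene and anti addition of the phenoxide gives the (E)-1,2-dichlorovinyl ether, the standard first stage of ynol ether synthesis from phenols.

**Step 7**
Reactants: 14 tert-butyl({4-[(E)-1,2-dichlorovinyloxy]phenyl}methoxy)dimethylsilane
Product: 17 tert-butyl{[4-(ethynyloxy)phenyl]methoxy}dimethylsilane, via aryloxychloroacetylene 15 (not isolated), via lithium aryloxyacetylide 16 (not isolated)
Conditions: n-BuLi (2.3 equiv), THF, −78 to −40 °C; H2O quench at −78 °C; filtration through Et3N-deactivated silica, stored cold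
Reagents that add atoms: none
Why: Dehydrochlorination, chlorine–lithium exchange by the second equivalent of n-BuLi and protonation form the established dichlorovinyl ether route to terminal aryl ethynyl ethers, and the silyl ether is inert at this temperature.

**Step 8**
Reactants: 9 3-[2-(4-benzyloxyphenyl)ethyl]cyclobut-2-en-1-one; 17 tert-butyl{[4-(ethynyloxy)phenyl]methoxy}dimethylsilane
Product: 22 3-[2-(4-benzyloxyphenyl)ethyl]-5-{4-[(tert-butyldimethylsilyloxy)methyl]phenoxy}phenol, via vinylketene 18 (not isolated), via 4-vinylcyclobutenone 19 (not isolated), via dienylketene 20 (not isolated), via cyclohexadienone 21 (not isolated)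
Conditions: 17 (1.5 equiv), toluene, Ar, sealed tube, 80 °C then 110 °C
Reagents that add atoms: none
Why: Proposed new method: the closest known reaction type is the Danheiser benzannulation of cyclobutenones with alkoxy-, silyloxy-, thio- and amino-substituted alkynes, and an aryl ynol ether is a ketenophile class not yet shown in it. Four-electron conrotatory opening of 9 gives vinylketene 18, which takes up 17 in a [2+2] cycloaddition where the nucleophilic terminal alkyne carbon attacks the ketene carbonyl carbon (C1–C6 bond) and the oxygen-bearing carbon bonds to the ketene alpha carbon (C4–C5 bond). Cyclobutenone 19 reopens to dienylketene 20, ring B closes by six-electron disrotatory electrocyclisation that re-forms C1–C2, and dienone 21 tautomerises to phenol 22, so no stereocentre remains. The only selectivity needed is the orientation of the [2+2] step, and the oxygen lone pair of 17 polarises the triple bond so that hydroxyl, aryloxy group and chain end up mutually meta. The aryloxy oxygen is a weaker donor than an alkoxy oxygen but comparable to the acylated nitrogen of ynamides that do react, and 17 has no C–H beta to oxygen through which a retro-ene loss of ketene could occur at 110 °C. The excess of 17 should keep the vinylketene from being intercepted by the product phenol.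

**Step 9**
Reactants: 22 3-[2-(4-benzyloxyphenyl)ethyl]-5-{4-[(tert-butyldimethylsilyloxy)methyl]phenoxy}phenol
Product: 23 tert-butyl[(4-{3-[2-(4-benzyloxyphenyl)ethyl]-5-methoxyphenoxy}phenyl)methoxy]dimethylsilane
Conditions: MeI, K2CO3, acetone, 50 °C
Reagents that add atoms: iodomethane, CI
Why: Williamson O-methylation meets a single free hydroxyl group, so the position of the methyl ether is unambiguous.

**Step 10**
Reactants: 23 tert-butyl[(4-{3-[2-(4-benzyloxyphenyl)ethyl]-5-methoxyphenoxy}phenyl)methoxy]dimethylsilane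
Product: 24 (4-{3-[2-(4-benzyloxyphenyl)ethyl]-5-methoxyphenoxy}phenyl)methanol
Conditions: TBAF, THF, 0 °C to rt
Reagents that add atoms: none
Why: Fluoride-driven Si–O cleavage is selective for the silyl ether and leaves the benzyl, methyl and diaryl ethers alone.

**Step 11**
Reactants: 24 (4-{3-[2-(4-benzyloxyphenyl)ethyl]-5-methoxyphenoxy}phenyl)methanol
Product: 25 4-{3-[2-(4-benzyloxyphenyl)ethyl]-5-methoxyphenoxy}benzaldehyde
Conditions: MnO2, CH2Cl2, rt
Reagents that add atoms: none
Why: Activated MnO2 oxidises benzylic alcohols to aldehydes without over-oxidation and does not attack the bibenzyl methylenes.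

**Step 12**
Reactants: 26 methyl 2,4-dihydroxy-6-methylbenzoate (methyl orsellinate)
Product: 27 methyl 2-hydroxy-4-methoxy-6-methylbenzoate
Conditions: MeI (1.05 equiv), K2CO3, acetone, reflux
Reagents that add atoms: iodomethane, CI
Why: The C2 hydroxyl is tied up in a hydrogen bond to the ester carbonyl, so one equivalent of MeI alkylates only the C4 phenoxide (selective Williamson etherification).

**Step 13**
Reactants: 27 methyl 2-hydroxy-4-methoxy-6-methylbenzoate
Product: 28 methyl 2-benzyloxy-4-methoxy-6-methylbenzoate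
Conditions: BnBr, K2CO3, DMF, 60 °C
Reagents that add atoms: benzyl bromide, BrCc1ccccc1
Why: Williamson benzylation in a dipolar aprotic solvent overcomes the chelation of the remaining phenol and installs a group that leaves in the final hydrogenolysis.

**Step 14**
Reactants: 28 methyl 2-benzyloxy-4-methoxy-6-methylbenzoate; 25 4-{3-[2-(4-benzyloxyphenyl)ethyl]-5-methoxyphenoxy}benzaldehyde
Product: 31 rac-8-benzyloxy-3-(4-{3-[2-(4-benzyloxyphenyl)ethyl]-5-methoxyphenoxy}phenyl)-6-methoxyisochroman-1-one, via lithiated toluate 29 (not isolated), via lithium alkoxide 30 (not isolated)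
Conditions: 28, LiN(i-Pr)2, THF, −78 °C; then 25, −78 to 0 °C; AcOH quench
Reagents that add atoms: none
Why: Lateral lithiation of an ortho-toluate, addition to a non-enolisable aryl aldehyde and spontaneous lactonisation form the standard toluate-anion route to 3-aryl-3,4-dihydroisocoumarins, and the new C3 centre is formed racemic without consequence because step 15 removes it.

**Step 15**
Reactants: 31 rac-8-benzyloxy-3-(4-{3-[2-(4-benzyloxyphenyl)ethyl]-5-methoxyphenoxy}phenyl)-6-methoxyisochroman-1-one
Product: 33 2-hydroxy-6-[2-(4-{3-[2-(4-hydroxyphenyl)ethyl]-5-methoxyphenoxy}phenyl)ethyl]-4-methoxybenzoic acid (CNP0188714.0), via debenzylated lactone 32 (not isolated)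
Conditions: H2 (1 atm), 10% Pd/C, EtOAc–MeOH, rt
Reagents that add atoms: none
Why: Palladium-catalysed hydrogenolysis cleaves the two aryl benzyl ethers and the benzylic C3–O bond of the lactone (a cyclic benzylic ester activated by the para aryloxy group), freeing the decarboxylation-prone salicylic acid under neutral conditions at room temperature.

**Compound list**
1 | 4-benzyloxybenzyl chloride | ClCc1ccc(OCc2ccccc2)cc1 | starting material
2 | 1-(trimethylsilyl)propyne | CC#C[Si](C)(C)C | starting material
3 | 3-lithio-1-(trimethylsilyl)propyne | [Li]CC#C[Si](C)(C)C | intermediate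
4 | [4-(4-benzyloxyphenyl)but-1-yn-1-yl]trimethylsilane | C[Si](C)(C)C#CCCc1ccc(OCc2ccccc2)cc1 | intermediate
5 | 1-benzyloxy-4-(but-3-yn-1-yl)benzene | C#CCCc1ccc(OCc2ccccc2)cc1 | intermediate
6 | trichloroacetyl chloride | O=C(Cl)C(Cl)(Cl)Cl | starting material
7 | dichloroketene | O=C=C(Cl)Cl | intermediate
8 | 3-[2-(4-benzyloxyphenyl)ethyl]-4,4-dichlorocyclobut-2-en-1-one | O=C1C=C(CCc2ccc(OCc3ccccc3)cc2)C1(Cl)Cl | intermediate
9 | 3-[2-(4-benzyloxyphenyl)ethyl]cyclobut-2-en-1-one | O=C1C=C(CCc2ccc(OCc3ccccc3)cc2)C1 | intermediate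
10 | 4-hydroxybenzyl alcohol | OCc1ccc(O)cc1 | starting material
11 | 4-[(tert-butyldimethylsilyloxy)methyl]phenol | CC(C)(C)[Si](C)(C)OCc1ccc(O)cc1 | intermediate
12 | trichloroethylene | ClC=C(Cl)Cl | starting material
13 | dichloroacetylene | ClC#CCl | intermediate
14 | tert-butyl({4-[(E)-1,2-dichlorovinyloxy]phenyl}methoxy)dimethylsilane | CC(C)(C)[Si](C)(C)OCc1ccc(O/C(Cl)=C\Cl)cc1 | intermediate
15 | tert-butyl({4-[(chloroethynyl)oxy]phenyl}methoxy)dimethylsilane | ClC#COc1ccc(CO[Si](C)(C)C(C)(C)C)cc1 | intermediate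
16 | lithium {4-[(tert-butyldimethylsilyloxy)methyl]phenoxy}acetylide | [Li]C#COc1ccc(CO[Si](C)(C)C(C)(C)C)cc1 | intermediate
17 | tert-butyl{[4-(ethynyloxy)phenyl]methoxy}dimethylsilane | C#COc1ccc(CO[Si](C)(C)C(C)(C)C)cc1 | intermediate
18 | 3-[2-(4-benzyloxyphenyl)ethyl]buta-1,3-dien-1-one (vinylketene) | O=C=CC(=C)CCc1ccc(OCc2ccccc2)cc1 | intermediate
19 | rac-4-[4-(4-benzyloxyphenyl)but-1-en-2-yl]-3-{4-[(tert-butyldimethylsilyloxy)methyl]phenoxy}cyclobut-2-en-1-one | O=C1C=C(Oc2ccc(CO[Si](C)(C)C(C)(C)C)cc2)C1C(=C)CCc1ccc(OCc2ccccc2)cc1 | intermediate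
20 | (3E)-7-(4-benzyloxyphenyl)-3-{4-[(tert-butyldimethylsilyloxy)methyl]phenoxy}-5-methylidenehepta-1,3-dien-1-one (dienylketene) | O=C=C/C(Oc1ccc(CO[Si](C)(C)C(C)(C)C)cc1)=C\C(=C)CCc1ccc(OCc2ccccc2)cc1 | intermediate
21 | 5-[2-(4-benzyloxyphenyl)ethyl]-3-{4-[(tert-butyldimethylsilyloxy)methyl]phenoxy}cyclohexa-2,4-dien-1-one | O=C1C=C(Oc2ccc(CO[Si](C)(C)C(C)(C)C)cc2)C=C(CCc2ccc(OCc3ccccc3)cc2)C1 | intermediate
22 | 3-[2-(4-benzyloxyphenyl)ethyl]-5-{4-[(tert-butyldimethylsilyloxy)methyl]phenoxy}phenol | Oc1cc(CCc2ccc(OCc3ccccc3)cc2)cc(Oc2ccc(CO[Si](C)(C)C(C)(C)C)cc2)c1 | intermediate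
23 | tert-butyl[(4-{3-[2-(4-benzyloxyphenyl)ethyl]-5-methoxyphenoxy}phenyl)methoxy]dimethylsilane | COc1cc(CCc2ccc(OCc3ccccc3)cc2)cc(Oc2ccc(CO[Si](C)(C)C(C)(C)C)cc2)c1 | intermediate
24 | (4-{3-[2-(4-benzyloxyphenyl)ethyl]-5-methoxyphenoxy}phenyl)methanol | COc1cc(CCc2ccc(OCc3ccccc3)cc2)cc(Oc2ccc(CO)cc2)c1 | intermediate
25 | 4-{3-[2-(4-benzyloxyphenyl)ethyl]-5-methoxyphenoxy}benzaldehyde | COc1cc(CCc2ccc(OCc3ccccc3)cc2)cc(Oc2ccc(C=O)cc2)c1 | intermediate
26 | methyl 2,4-dihydroxy-6-methylbenzoate | COC(=O)c1c(C)cc(O)cc1O | starting material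
27 | methyl 2-hydroxy-4-methoxy-6-methylbenzoate | COC(=O)c1c(C)cc(OC)cc1O | intermediate
28 | methyl 2-benzyloxy-4-methoxy-6-methylbenzoate | COC(=O)c1c(C)cc(OC)cc1OCc1ccccc1 | intermediate
29 | methyl 2-benzyloxy-6-(lithiomethyl)-4-methoxybenzoate | [Li]Cc1cc(OC)cc(OCc2ccccc2)c1C(=O)OC | intermediate
30 | lithium alkoxide of the racemic aldol adduct of 29 and 25 | [Li]OC(Cc1cc(OC)cc(OCc2ccccc2)c1C(=O)OC)c1ccc(Oc2cc(OC)cc(CCc3ccc(OCc4ccccc4)cc3)c2)cc1 | intermediate
31 | rac-8-benzyloxy-3-(4-{3-[2-(4-benzyloxyphenyl)ethyl]-5-methoxyphenoxy}phenyl)-6-methoxyisochroman-1-one | O=C1OC(c2ccc(Oc3cc(OC)cc(CCc4ccc(OCc5ccccc5)cc4)c3)cc2)Cc2cc(OC)cc(OCc3ccccc3)c21 | intermediate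
32 | rac-8-hydroxy-3-(4-{3-[2-(4-hydroxyphenyl)ethyl]-5-methoxyphenoxy}phenyl)-6-methoxyisochroman-1-one | O=C1OC(c2ccc(Oc3cc(OC)cc(CCc4ccc(O)cc4)c3)cc2)Cc2cc(OC)cc(O)c21 | intermediate
33 | 2-hydroxy-6-[2-(4-{3-[2-(4-hydroxyphenyl)ethyl]-5-methoxyphenoxy}phenyl)ethyl]-4-methoxybenzoic acid | COc1cc(CCc2ccc(O)cc2)cc(Oc2ccc(CCc3cc(OC)cc(O)c3C(=O)O)cc2)c1 | target

**Total step count:** 15.
**Longest linear sequence:** 10 steps (steps 1–4, 8–11, 14, 15, from 1).

**Steps most likely to fail**

Step 8. The terminal aryl ynol ether may oligomerise on heating, or it may trap the vinylketene too slowly. In the latter case ketene dimerisation or acylation of the product phenol would take over.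

The fallback sets out from 9 and keeps the ring B construction, but uses the established alkoxyalkyne version and forms the diaryl ether afterwards.
- Compound 9 would be heated (toluene, sealed tube, 80 then 110 °C) with methoxyacetylene F1, freshly made from chloroacetaldehyde dimethyl acetal and NaNH2 in liquid NH3.
- This should give 3-[2-(4-benzyloxyphenyl)ethyl]-5-methoxyphenol F2. Here the alkyne oxygen is already the C1 methyl ether and the ketene oxygen is the free C5 phenol.
- Nucleophilic aromatic substitution of F2 on 4-fluorobenzaldehyde (K2CO3, DMF, 120 °C) then returns to the route at 25.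
- Steps 5–7 and 9–11 become unnecessary.

Step 15. The hydrogenolysis may stop after loss of the two benzyl ethers, leaving the lactone C3–O bond intact.

The fallback sets out from 31 and replaces C–O hydrogenolysis by elimination followed by alkene hydrogenation.
- KOt-Bu in THF (0 °C to rt) would deprotonate C4 and expel the carboxylate (E1cB).
- After acidification this should give 2-benzyloxy-6-[(E)-2-(4-{3-[2-(4-benzyloxyphenyl)ethyl]-5-methoxyphenoxy}phenyl)ethenyl]-4-methoxybenzoic acid F3.
- Hydrogenation of F3 (H2, 10% Pd/C, EtOAc–MeOH, rt) saturates the stilbene and removes both benzyl groups, returning at 33.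

Step 14. Three processes could erode this step: self-condensation of the toluate anion, reversal of the carbonyl addition on warming, and incomplete lactonisation.

The fallback sets out from 24 and forms the same C–C bond by SN2 alkylation instead of carbonyl addition.
- An Appel reaction (CBr4, PPh3, CH2Cl2, 0 °C) would give 1-[2-(4-benzyloxyphenyl)ethyl]-3-[4-(bromomethyl)phenoxy]-5-methoxybenzene F4.
- Anion 29 (from 28 and LiN(i-Pr)2, THF, −78 °C) would be alkylated by F4 to methyl 2-benzyloxy-6-[2-(4-{3-[2-(4-benzyloxyphenyl)ethyl]-5-methoxyphenoxy}phenyl)ethyl]-4-methoxybenzoate F5.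
- Saponification of the hindered ester (KOH, EtOH–H2O, reflux, then cold acidification) would give 2-benzyloxy-6-[2-(4-{3-[2-(4-benzyloxyphenyl)ethyl]-5-methoxyphenoxy}phenyl)ethyl]-4-methoxybenzoic acid F6.
- Debenzylation of F6 (H2, 10% Pd/C, EtOAc–MeOH, rt) returns at 33.

**Further compounds**
F1 | step 8 | methoxyacetylene | C#COC
F2 | step 8 | 3-[2-(4-benzyloxyphenyl)ethyl]-5-methoxyphenol | COc1cc(O)cc(CCc2ccc(OCc3ccccc3)cc2)c1
F3 | step 15 | 2-benzyloxy-6-[(E)-2-(4-{3-[2-(4-benzyloxyphenyl)ethyl]-5-methoxyphenoxy}phenyl)ethenyl]-4-methoxybenzoic acid | O=C(O)c1c(OCc2ccccc2)cc(OC)cc1/C=C/c1ccc(Oc2cc(OC)cc(CCc3ccc(OCc4ccccc4)cc3)c2)cc1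
F4 | step 14 | 1-[2-(4-benzyloxyphenyl)ethyl]-3-[4-(bromomethyl)phenoxy]-5-methoxybenzene | COc1cc(CCc2ccc(OCc3ccccc3)cc2)cc(Oc2ccc(CBr)cc2)c1
F5 | step 14 | methyl 2-benzyloxy-6-[2-(4-{3-[2-(4-benzyloxyphenyl)ethyl]-5-methoxyphenoxy}phenyl)ethyl]-4-methoxybenzoate | COC(=O)c1c(CCc2ccc(Oc3cc(OC)cc(CCc4ccc(OCc5ccccc5)cc4)c3)cc2)cc(OC)cc1OCc1ccccc1
F6 | step 14 | 2-benzyloxy-6-[2-(4-{3-[2-(4-benzyloxyphenyl)ethyl]-5-methoxyphenoxy}phenyl)ethyl]-4-methoxybenzoic acid | O=C(O)c1c(CCc2ccc(Oc3cc(OC)cc(CCc4ccc(OCc5ccccc5)cc4)c3)cc2)cc(OC)cc1OCc1ccccc1
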